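The numbers in the tables are calculated for substances that don't exist.

Count X first.

| flask | J | X | remark | time |
|---|---|---|---|---|
| eta | 0.015 M | 0.019 M | run made earlier |  |
| theta | 0.11 M | 0.019 M | run made earlier |  |
| zeta | 0.36 M | 0.019 M | run made earlier |  |
| midnight | 0.020 M | 0.0190 M |  | 40 min |
| autumn | 0.060 M | 0.0190 M |  | 40 min |
| winter | 0.15 M | 0.0190 M |  | 40 min |
| spring | 0.50 M | 0.0190 M |  | 40 min |

| run | time / min | G / % | J / % |
|---|---|---|---|
| eta | 1.50 | 10.0 | 87.5 |
| eta | 3.00 | 16.5 | 76.2 |
| eta | 6.00 | 27.9 | 63.0 |
| eta | 10.0 | 35.4 | 50.1 |
| eta | 20.0 | 47.9 | 40.1 |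
| theta | 4.00 | 11.5 | 76.8 |
| theta | 8.00 | 14.5 | 71.6 |
| theta | 12.0 | 18.7 | 71.4 |
| theta | 15.0 | 17.0 | 70.1 |
| theta | 20.0 | 14.8 | 69.8 |
| zeta | 4.00 | 6.8 | 88.5 |
| zeta | 8.00 | 5.4 | 89.9 |
| zeta | 12.0 | 3.3 | 88.5 |
| zeta | 15.0 | 4.8 | 90.0 |
| zeta | 20.0 | 4.4 | 92.1 |

(standard deviation of a reading: 1 percentage point)

- what was read earlier has a scatter of 1 percentage point, one standard deviation
- "hardly changes" means that all values lie within two and a half points (for a concentration: within two and a half percent of the largest)
- a reading of J is of its free form alone

* amount of G at the end, in percent of the J charged for midnight, autumn, winter, spring, in this order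
* the shape of the row from first to last (hardly changes / falls, then rises / falls all the way / rises, then falls / rises all the way)

Take the main step by itself: if one X turns one J into one G, then G, as a fraction of the J charged, stops at the charge of X over the charge of J, which for midnight is 95.0%, and you may call this the ceiling, with X as the limiting reagent of that step, its charge being smaller than any J charge asked. For autumn, winter and spring the ceiling is 31.7%, 12.7% and 3.80%, so this first row falls from end to end.

Now add speed, which matters for midnight, where the charges nearly match. In the eta run G gains 12 percentage points between 10.0 min and 20.0 min, a doubling of time, and one more such gain on its last reading gives 60.4% as my first answer for midnight at 40 min. Put that answer back in: it would leave 36.4% of midnight's X, less than the 62.2% that the last G reading of eta implies for the X of eta, and at equal fractions of J the speed of the main step follows X, so the last gain shrinks to 7.3 points and my second round gives 55.2%.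

Then the rest, as the readings show it. In eta 12.0% of the J charged reads as neither J nor G at 20.0 min, so free J runs below what G alone implies, and I would lean under my midnight figure. In the theta run, whose ceiling is 17.3%, the readings from 8.00 min on average 94.1% of that ceiling, and applying this share gives me 29.8%, 11.9% and 3.57% for the other flasks.

The forecast, holding of X that G “is capped by it”, says 60%, 30.5%, 12.3% and 3.7%, falls all the way, which at midnight stands higher than my figure.

The flask gives 48.9%, 27.5%, 12.5% and 3.80%, falls all the way.

    J + Q → E (k = 0.0110 L mol⁻¹ s⁻¹)
    J + X ⇌ G + Q (K = 0.600, k = 0.0570 L mol⁻¹ s⁻¹)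
    J + Q ⇌ Z, settled at all times (K = 93.0 L mol⁻¹)
    Q → D (k = 4.60 × 10⁻⁴ s⁻¹)

At midnight 48% of the X charged is still there at 40.0 min, and the share of X used, taken of the ceiling of 95.0%, gives 49.4% as G. In autumn 13% of the X charged is left at 40.0 min, and the share used, taken of the autumn ceiling of 31.7%, gives 27.6% as G.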